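Ring B is cut at two bonds: the one from its ketone carbon (the carbonyl next to the C(CH3)2 carbon) to the ring CH carbon that later carries the acetyl group, and the one from the adjacent oxygen-bearing carbon to the carbon that holds the ring A methylene. Heating a 2-arylmethyl-3-ethoxy-4,4-dimethylcyclobutenone, whose ring A phenols are benzylated, with (triisopropylsiloxy)acetylene should insert both alkyne carbons and close the six-membered ring in one operation. The step exploits the quaternary C(CH3)2 carbon of ring B: it carries no hydrogen, so the annulation cannot aromatise and stops at the cyclohexadienone level with all three ring oxygens already in their 1,3,5 positions.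

Key step: step 10

Remark on the chemistry: ring B of 24, 26 and 27 is an enolised cyclic β-triketone and is written as one tautomer (27 as in the target SMILES); with a quaternary carbon next to the ketone, the annulation product 23 can only be a cyclohexa-2,4-dien-1-one (C1 ketone, C2 H, C3 OSi, C4 CH2Ar, C5 OEt, C6 CMe2) and is named so.

Step 1
Reactants: 1 2-methylphloroglucinol; 2 butyryl chloride
Product: 3 1-(2,4,6-trihydroxy-3-methylphenyl)butan-1-one
Conditions: AlCl3 (3.5 equiv), PhNO2–CH2Cl2, 0 to 50 °C; dilute HCl work-up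
Reagents that add atoms: none
Why: Friedel–Crafts C-acylation of a symmetric, strongly activated triphenol whose two free ring positions are equivalent, the first acyl group deactivating the ring towards a second one.

Step 2
Reactants: 3 1-(2,4,6-trihydroxy-3-methylphenyl)butan-1-one
Product: 4 aspidinol [1-(2,6-dihydroxy-4-methoxy-3-methylphenyl)butan-1-one]
Conditions: Me2SO4 (1.0 equiv), K2CO3 (1.0 equiv), acetone, rt
Reagents that add atoms: dimethyl sulfate, COS(=O)(=O)OC
Why: Williamson-type partial O-methylation: the hydroxyl para to the ketone is the most acidic and the only one that takes no part in the hydrogen-bonded chelate with the carbonyl, so one equivalent of alkylating agent should react there first.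

Step 3
Reactants: 4 aspidinol
Product: 6 3-butanoyl-2,4-dihydroxy-6-methoxy-5-methylbenzaldehyde, via α-chloro ether 5 (not isolated)
Conditions: Cl2CHOMe (1.5 equiv), TiCl4 (3 equiv), CH2Cl2, −10 to 0 °C; then 1 M HCl (aq)
Reagents that add atoms: dichloromethyl methyl ether, COC(Cl)Cl; water, O
Why: Rieche formylation, in which the TiCl4-activated ether substitutes the single unsubstituted, doubly oxygen-flanked ring carbon and the α-chloro ether 5 is hydrolysed to the aldehyde on work-up.

Step 4
Reactants: 6 3-butanoyl-2,4-dihydroxy-6-methoxy-5-methylbenzaldehyde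
Product: 7 2,4-bis(benzyloxy)-3-butanoyl-6-methoxy-5-methylbenzaldehyde
Conditions: BnBr (2.5 equiv), K2CO3 (3 equiv), n-Bu4NI (cat.), DMF, 60 °C
Reagents that add atoms: benzyl bromide, BrCc1ccccc1
Why: Williamson etherification of the two carbonyl-chelated phenols, which carbonate in warm DMF should O-benzylate.

Step 5
Reactants: 8 isobutyryl chloride; 9 ethoxyacetylene
Product: 11 3-ethoxy-4,4-dimethylcyclobut-2-en-1-one, via dimethylketene 10 (not isolated)
Conditions: Et3N (1.2 equiv), 9 (1.5 equiv), Et2O, rt
Reagents that add atoms: none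
Why: Ketene–ynol ether [2+2] cycloaddition: dimethylketene freed by dehydrochlorination is attacked at its carbonyl carbon by the unsubstituted alkyne carbon, which fixes the 3-ethoxy-4,4-dimethyl pattern.

Step 6
Reactants: 11 3-ethoxy-4,4-dimethylcyclobut-2-en-1-one
Product: 12 2,2-dimethylcyclobutane-1,3-dione
Conditions: 1 M HCl (aq), THF, rt
Reagents that add atoms: water, O
Why: Acid hydrolysis of a vinylogous ester (addition of water at the ethoxy-bearing carbon and loss of ethanol) to the strongly acidic cyclic 1,3-dione.

Step 7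
Reactants: 7 2,4-bis(benzyloxy)-3-butanoyl-6-methoxy-5-methylbenzaldehyde; 12 2,2-dimethylcyclobutane-1,3-dione
Product: 14 2-{[2,4-bis(benzyloxy)-3-butanoyl-6-methoxy-5-methylphenyl]methyl}-3-hydroxy-4,4-dimethylcyclobut-2-en-1-one (enol form of the 2-substituted dione), via arylidene dione 13 (not isolated)
Conditions: Hantzsch ester (diethyl 2,6-dimethyl-1,4-dihydropyridine-3,5-dicarboxylate, 1.1 equiv), L-proline (20 mol %), CH2Cl2, rt
Reagents that add atoms: none
Why: Three-component organocatalytic reductive alkylation: Knoevenagel condensation of the acidic cyclic 1,3-dione with the aldehyde gives the very electrophilic arylidene dione 13, which the Hantzsch ester should reduce by conjugate hydride transfer before a second dione can add, while the hindered aryl ketone stays untouched.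

Step 8
Reactants: 14 2-{[2,4-bis(benzyloxy)-3-butanoyl-6-methoxy-5-methylphenyl]methyl}-3-hydroxy-4,4-dimethylcyclobut-2-en-1-one
Product: 15 2-{[2,4-bis(benzyloxy)-3-butanoyl-6-methoxy-5-methylphenyl]methyl}-3-ethoxy-4,4-dimethylcyclobut-2-en-1-one
Conditions: Et3OBF4 (1.2 equiv), i-Pr2NEt (1.3 equiv), CH2Cl2, 0 °C
Reagents that add atoms: triethyloxonium tetrafluoroborate, CC[O+](CC)CC.F[B-](F)(F)F
Why: O-alkylation of a vinylogous acid with a Meerwein salt: the hard oxonium electrophile ethylates the enolate oxygen, and because the two carbonyl groups of 14 are mirror-related only one enol ether can form.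

Step 9
Reactants: 16 acetylene
Product: 19 (triisopropylsiloxy)acetylene, via lithium acetylide 17 (not isolated), via lithium ethynolate 18 (not isolated)
Conditions: n-BuLi (1.0 equiv), excess C2H2, THF, −78 °C; t-BuOOLi [from t-BuOOH and LiN(SiMe3)2, THF, −78 °C], −78 to 0 °C; i-Pr3SiOTf, −78 to 0 °C
Reagents that add atoms: tert-butyl hydroperoxide, CC(C)(C)OO; triisopropylsilyl trifluoromethanesulfonate, CC(C)[Si](OS(=O)(=O)C(F)(F)F)(C(C)C)C(C)C
Why: Electrophilic oxygenation of a lithium acetylide by lithium tert-butyl peroxide gives the ynolate, and the bulky silyl triflate should silylate this ambident anion on oxygen (ynolate O-silylation).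

Step 10
Reactants: 15 2-{[2,4-bis(benzyloxy)-3-butanoyl-6-methoxy-5-methylphenyl]methyl}-3-ethoxy-4,4-dimethylcyclobut-2-en-1-one; 19 (triisopropylsiloxy)acetylene
Product: 23 4-{[2,4-bis(benzyloxy)-3-butanoyl-6-methoxy-5-methylphenyl]methyl}-5-ethoxy-6,6-dimethyl-3-[(triisopropylsilyl)oxy]cyclohexa-2,4-dien-1-one, via vinylketene 20 (not isolated), via vinylcyclobutenone 21 (not isolated), via dienylketene 22 (not isolated)
Conditions: 19 (3 equiv), toluene (0.2 M), argon, sealed tube, 80 then 110 °C
Reagents that add atoms: none
Why: Danheiser-type cyclobutenone–ynol ether annulation: thermal four-electron electrocyclic opening of 15 cleaves the C(=O)–CMe2 bond to vinylketene 20, whose ketene C=C undergoes a polarised [2+2] cycloaddition with 19 to give 4-vinylcyclobutenone 21, and a second four-electron opening gives dienylketene 22. Ring B then closes by a thermal six-electron electrocyclisation of 22 in which the ketene carbon bonds again to the CMe2 terminus, so that overall the two alkyne carbons are inserted between the carbonyl carbon and the arylmethyl-bearing carbon of 15, driven by the strain released from two cyclobutenones. The closest known reaction type is the benzannulation of cyclobutenones with alkoxy- or siloxyalkynes, which here must stop at the cyclohexa-2,4-dienone because the quaternary CMe2 carbon has no hydrogen to give up for tautomerisation to a phenol. No stereocentre remains in 23 (the one in 21 is lost on ring opening), and the ring openings are reversible, so a dienylketene isomer that cannot cyclise can return. The selectivity needed is the regiochemistry of the [2+2] step, secured by the polarity of the partners: the nucleophilic unsubstituted carbon of 19 attacks the electrophilic ketene carbonyl carbon, which leaves the single ring CH between the ketone and the siloxy carbon, exactly where the acetyl group is needed. Benzylation of both ring A phenols removes every O–H that could trap the ketenes, and because 15 is a single enol ether no regioisomer enters the step.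

Step 11
Reactants: 23 4-{[2,4-bis(benzyloxy)-3-butanoyl-6-methoxy-5-methylphenyl]methyl}-5-ethoxy-6,6-dimethyl-3-[(triisopropylsilyl)oxy]cyclohexa-2,4-dien-1-one
Product: 24 4-{[2,4-bis(benzyloxy)-3-butanoyl-6-methoxy-5-methylphenyl]methyl}-3,5-dihydroxy-6,6-dimethylcyclohexa-2,4-dien-1-one (dienol tautomer of the 1,3,5-trione)
Conditions: 2 M HCl (aq)–THF, 40 °C
Reagents that add atoms: water, O
Why: Acid hydrolysis of the silyl enol ether and then of the vinylogous ethyl ester unmasks the cyclic β-triketone, while benzyl aryl ethers and the aryl ketone are stable to dilute acid.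

Step 12
Reactants: 24 4-{[2,4-bis(benzyloxy)-3-butanoyl-6-methoxy-5-methylphenyl]methyl}-3,5-dihydroxy-6,6-dimethylcyclohexa-2,4-dien-1-one
Product: 26 2-acetyl-6-{[2,4-bis(benzyloxy)-3-butanoyl-6-methoxy-5-methylphenyl]methyl}-3,5-dihydroxy-4,4-dimethylcyclohexa-2,5-dien-1-one, via enol acetate 25 (not isolated)
Conditions: AcCl (1.1 equiv), Et3N (2.5 equiv), CH2Cl2, 0 °C; then DMAP (0.3 equiv), rt; dilute HCl work-up
Reagents that add atoms: acetyl chloride, CC(Cl)=O
Why: O-acylation followed by DMAP-catalysed O-to-C acyl migration (enol ester to β-triketone rearrangement): reversible acyl transfer should funnel the acetyl group to the only unsubstituted ring carbon, where the strongly chelated 2-acyl-1,3-dione enol is the most stable product.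

Step 13
Reactants: 26 2-acetyl-6-{[2,4-bis(benzyloxy)-3-butanoyl-6-methoxy-5-methylphenyl]methyl}-3,5-dihydroxy-4,4-dimethylcyclohexa-2,5-dien-1-one
Product: 27 2-acetyl-6-[(3-butanoyl-2,4-dihydroxy-6-methoxy-5-methylphenyl)methyl]-3,5-dihydroxy-4,4-dimethylcyclohexa-2,5-dien-1-one (target)
Conditions: H2 (1 atm), 10% Pd/C, EtOAc, rt
Reagents that add atoms: none
Why: Catalytic hydrogenolysis of the two benzyl aryl ethers under neutral conditions, which should leave the chelated aryl ketone, the methylene bridge and the fully substituted enolised triketone of ring B unreduced.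

Compound list
1 | 2-methylphloroglucinol | Cc1c(O)cc(O)cc1O | starting material
2 | butyryl chloride | CCCC(Cl)=O | starting material
3 | 1-(2,4,6-trihydroxy-3-methylphenyl)butan-1-one | CCCC(=O)c1c(O)cc(O)c(C)c1O | intermediate
4 | aspidinol, 1-(2,6-dihydroxy-4-methoxy-3-methylphenyl)butan-1-one | CCCC(=O)c1c(O)cc(OC)c(C)c1O | intermediate
5 | 1-{3-[chloro(methoxy)methyl]-2,6-dihydroxy-4-methoxy-5-methylphenyl}butan-1-one (α-chloro ether, racemic, not isolated) | CCCC(=O)c1c(O)c(C)c(OC)c(C(Cl)OC)c1O | intermediate
6 | 3-butanoyl-2,4-dihydroxy-6-methoxy-5-methylbenzaldehyde | CCCC(=O)c1c(O)c(C)c(OC)c(C=O)c1O | intermediate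
7 | 2,4-bis(benzyloxy)-3-butanoyl-6-methoxy-5-methylbenzaldehyde | CCCC(=O)c1c(OCc2ccccc2)c(C)c(OC)c(C=O)c1OCc1ccccc1 | intermediate
8 | isobutyryl chloride | CC(C)C(Cl)=O | starting material
9 | ethoxyacetylene | CCOC#C | starting material
10 | dimethylketene (not isolated) | CC(C)=C=O | intermediate
11 | 3-ethoxy-4,4-dimethylcyclobut-2-en-1-one | CCOC1=CC(=O)C1(C)C | intermediate
12 | 2,2-dimethylcyclobutane-1,3-dione | CC1(C)C(=O)CC1=O | intermediate
13 | 2-{[2,4-bis(benzyloxy)-3-butanoyl-6-methoxy-5-methylphenyl]methylidene}-4,4-dimethylcyclobutane-1,3-dione (arylidene dione, not isolated) | CCCC(=O)c1c(OCc2ccccc2)c(C)c(OC)c(C=C2C(=O)C(C)(C)C2=O)c1OCc1ccccc1 | intermediate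
14 | 2-{[2,4-bis(benzyloxy)-3-butanoyl-6-methoxy-5-methylphenyl]methyl}-3-hydroxy-4,4-dimethylcyclobut-2-en-1-one | CCCC(=O)c1c(OCc2ccccc2)c(C)c(OC)c(CC2=C(O)C(C)(C)C2=O)c1OCc1ccccc1 | intermediate
15 | 2-{[2,4-bis(benzyloxy)-3-butanoyl-6-methoxy-5-methylphenyl]methyl}-3-ethoxy-4,4-dimethylcyclobut-2-en-1-one | CCCC(=O)c1c(OCc2ccccc2)c(C)c(OC)c(CC2=C(OCC)C(C)(C)C2=O)c1OCc1ccccc1 | intermediate
16 | acetylene | C#C | starting material
17 | lithium acetylide (not isolated) | [Li]C#C | intermediate
18 | lithium ethynolate (not isolated) | [Li+].[O-]C#C | intermediate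
19 | (triisopropylsiloxy)acetylene | C#CO[Si](C(C)C)(C(C)C)C(C)C | intermediate
20 | 2-{[2,4-bis(benzyloxy)-3-butanoyl-6-methoxy-5-methylphenyl]methyl}-3-ethoxy-4-methylpenta-1,3-dien-1-one (vinylketene, not isolated) | CCCC(=O)c1c(OCc2ccccc2)c(C)c(OC)c(CC(=C=O)C(OCC)=C(C)C)c1OCc1ccccc1 | intermediate
21 | 4-{[2,4-bis(benzyloxy)-3-butanoyl-6-methoxy-5-methylphenyl]methyl}-4-(1-ethoxy-2-methylprop-1-en-1-yl)-3-[(triisopropylsilyl)oxy]cyclobut-2-en-1-one (vinylcyclobutenone, racemic, not isolated) | CCCC(=O)c1c(OCc2ccccc2)c(C)c(OC)c(CC2(C(OCC)=C(C)C)C(=O)C=C2O[Si](C(C)C)(C(C)C)C(C)C)c1OCc1ccccc1 | intermediate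
22 | (3E)-4-{[2,4-bis(benzyloxy)-3-butanoyl-6-methoxy-5-methylphenyl]methyl}-5-ethoxy-6-methyl-3-[(triisopropylsilyl)oxy]hepta-1,3,5-trien-1-one (dienylketene, ketenyl and ethoxyalkenyl groups cis, not isolated) | CCCC(=O)c1c(OCc2ccccc2)c(C)c(OC)c(C/C(C(OCC)=C(C)C)=C(/C=C=O)O[Si](C(C)C)(C(C)C)C(C)C)c1OCc1ccccc1 | intermediate
23 | 4-{[2,4-bis(benzyloxy)-3-butanoyl-6-methoxy-5-methylphenyl]methyl}-5-ethoxy-6,6-dimethyl-3-[(triisopropylsilyl)oxy]cyclohexa-2,4-dien-1-one | CCCC(=O)c1c(OCc2ccccc2)c(C)c(OC)c(CC2=C(OCC)C(C)(C)C(=O)C=C2O[Si](C(C)C)(C(C)C)C(C)C)c1OCc1ccccc1 | intermediate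
24 | 4-{[2,4-bis(benzyloxy)-3-butanoyl-6-methoxy-5-methylphenyl]methyl}-3,5-dihydroxy-6,6-dimethylcyclohexa-2,4-dien-1-one | CCCC(=O)c1c(OCc2ccccc2)c(C)c(OC)c(CC2=C(O)C(C)(C)C(=O)C=C2O)c1OCc1ccccc1 | intermediate
25 | 2-{[2,4-bis(benzyloxy)-3-butanoyl-6-methoxy-5-methylphenyl]methyl}-3-hydroxy-4,4-dimethyl-5-oxocyclohexa-1,6-dien-1-yl acetate, written as 3-O-acetyl derivative of 24 (enol acetate, one of the interconverting O-acetyl isomers, not isolated) | CCCC(=O)c1c(OCc2ccccc2)c(C)c(OC)c(CC2=C(O)C(C)(C)C(=O)C=C2OC(C)=O)c1OCc1ccccc1 | intermediate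
26 | 2-acetyl-6-{[2,4-bis(benzyloxy)-3-butanoyl-6-methoxy-5-methylphenyl]methyl}-3,5-dihydroxy-4,4-dimethylcyclohexa-2,5-dien-1-one | CCCC(=O)c1c(OCc2ccccc2)c(C)c(OC)c(CC2=C(O)C(C)(C)C(O)=C(C(C)=O)C2=O)c1OCc1ccccc1 | intermediate
27 | 2-acetyl-6-[(3-butanoyl-2,4-dihydroxy-6-methoxy-5-methylphenyl)methyl]-3,5-dihydroxy-4,4-dimethylcyclohexa-2,5-dien-1-one | CCCC(=O)c1c(O)c(C)c(OC)c(CC2=C(O)C(C)(C)C(O)=C(C(C)=O)C2=O)c1O | target

Total step count: 13. Longest linear sequence: 10 steps (steps 1, 2, 3, 4, 7, 8, 10, 11, 12, 13); steps 5 and 6 and step 9 are side branches.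

Steps most likely to fail

Step 10. The vinylketene may be diverted before it meets the alkyne, by a 1,5-hydrogen shift from the methyl group that turns inward or by capture at an ether oxygen of ring A with benzyl transfer. Closure onto the fully substituted terminus may also be slow enough for the dienylketene to add a second alkyne. The fallback gives up the cycloaddition and sets out from aspidinol 4. Acetylfilicinic acid F1 is made from commercial 2,4,6-trihydroxyacetophenone by double C-methylation (MeI, NaOMe, MeOH). It is condensed with 4 and aqueous formaldehyde in dilute aqueous KOH at 0 °C, the classical methylene-bridge formation by Knoevenagel condensation and conjugate addition, and the mixture is acidified. The mixed dimer would be separated from the two symmetrical dimers, and the route is rejoined directly at the target 27.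

Step 7. Condensation at the doubly ortho-substituted, electron-rich aldehyde may be slow, and during that time the strained dione may be opened by the amine catalyst. The fallback sets out from aldehyde 7 and avoids both the amine and the condensation. Reduction with NaBH4 in MeOH–THF at −10 °C, selective for the aldehyde over the hindered ketone, gives the benzylic alcohol F2. Warming F2 with dione 12 in hexafluoroisopropanol at 40 °C (or TsOH cat. in MeNO2) should give acid-promoted dehydrative C-benzylation of the 1,3-dione through the 2,4,6-trioxygenated benzylic cation. The route is rejoined at 14.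

Step 9. The parent ynolate may be silylated at its unhindered carbon end to give a silylketene, and monolithium acetylide may disproportionate on warming before it is oxygenated. The fallback needs no silyl ynol ether and sets out from cyclobutenone 15. Commercial ethoxyacetylene 9 (5 equiv, toluene, sealed tube, 80 °C) is used as the ynol-ether partner in the same annulation and should give the bis(ethyl enol ether) dienone F3. Hydrolysis of both enol ethers of F3 with 2 M HCl (aq)–THF at 50 °C rejoins the route at 24.

Further compounds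
F1 | step 10 | acetylfilicinic acid, 2-acetyl-3,5-dihydroxy-4,4-dimethylcyclohexa-2,5-dien-1-one | CC(=O)C1=C(O)C(C)(C)C(O)=CC1=O
F2 | step 7 | 1-[2,6-bis(benzyloxy)-3-(hydroxymethyl)-4-methoxy-5-methylphenyl]butan-1-one | CCCC(=O)c1c(OCc2ccccc2)c(C)c(OC)c(CO)c1OCc1ccccc1
F3 | step 9 | 4-{[2,4-bis(benzyloxy)-3-butanoyl-6-methoxy-5-methylphenyl]methyl}-3,5-diethoxy-6,6-dimethylcyclohexa-2,4-dien-1-one | CCCC(=O)c1c(OCc2ccccc2)c(C)c(OC)c(CC2=C(OCC)C(C)(C)C(=O)C=C2OCC)c1OCc1ccccc1
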